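- I began from the ratio of X to E, 1.05 equiv in the flask, with more X than E, so that E was the limiting reagent; taking an even match of one X per E as the zero of my scale, I reckoned 0.0750 M as the X surplus, the X charged above one X for each E.

| setting | green | violet | flask |
|---|---|---|---|
| E | 1.5 M | 1.5 M | 1.5 M |
| X | 1.05 equiv | 1.05 equiv | 1.05 equiv |
| L | 0.75 mol% | 3 mol% | 1.5 mol% |
| remark | run made earlier | run made earlier |  |
| time |  |  | 80 min |

| run | time / min | Z / % | E / % |
|---|---|---|---|
| green | 2.50 | 74.5 | 4.4 |
| green | 8.00 | 94.2 | 2.4 |
| green | 15.0 | 96.5 | 0 |
| green | 20.0 | 98.0 | 0 |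
| green | 30.0 | 100.3 | 1.2 |
| green | 40.0 | 101.2 | 1.9 |
| green | 50.0 | 99.5 | 0.7 |
| violet | 6.00 | 97.9 | 0 |
| violet | 15.0 | 100.9 | 0 |
| violet | 20.0 | 97.9 | 0 |
| violet | 30.0 | 98.4 | 0 |
| violet | 40.0 | 100.7 | 1.4 |
| violet | 50.0 | 98.7 | 0 |

(standard deviation of a reading: 1 percentage point)

- reactions considered so far: L + J <-> D; E + L <-> L + J; X -> Q; X + D -> L + Z
- the reaction counts as stopped when no species that holds the E changes by six tenths of a point or more over the second half of the time

1. which holds at 80 min: what has brought the reaction to rest, or that it has not come to rest (no working catalyst is left / it is still moving / forward and back rates have come level / X has run out first / all of E has reacted)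
2. amount of Z at 80 min, in percent of the E charged

- My ledger for E opened with the last readings of the earlier runs: the green run stood at 99.5 % of Z and 0.7 % of E, and the violet run at 98.7 % of Z and 0 % of E, so against a scatter of 1 percentage point I saw no need for another entry at either loading.
- For the flask, whose 1.5 mol% of L lay between those loadings, I therefore entered the charge of 1.5 M of E as Z, which drew that same amount from the 1.575 M of X charged and left the surplus as the X that could go to Q or stay unspent.
- The forecast gave "all of E has reacted" and 99.7 % of Z at 80 min, on the ground that “The plateau does not depend on catalyst loading across a fourfold range”; my ledger entered the whole charge of E as Z, and the forecast's figure lay within the scatter of that entry.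
- The flask agreed with the forecast: "all of E has reacted", with >99.9 % of Z and 0 % of E at 80.0 min.

    L + J ⇌ D (K = 0.750 M⁻¹, k = 40.0 M⁻¹ s⁻¹)
    E + L ⇌ L + J (K = 4.20, k = 4.50 M⁻¹ s⁻¹)
    X → Q (k = 4.80 × 10⁻⁵ s⁻¹)
    X + D → L + Z (k = 3.00 M⁻¹ s⁻¹)

- In the flask at 80.0 min, the surplus of 0.0750 M stood as 0.0198 M of Q and 0.0553 M of unspent X, which was 3.51 % of its own charge, so the X side of the books closed as well. In the neighbouring flask with 0.630 equiv of X, the same reckoning put the surplus below zero, a shortfall of 0.555 M, or 37.0 % of the E charged. That neighbouring flask held 0 % of its X at 80.0 min, with 7.07 % of the E charged still as E, 29.7 % as J and 62.9 % as Z.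

Readings and results are simulated with constants of no real substance, noise included.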